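**Plan**
1. Retrosynthesis: the acid and both acetates go back to an E-alkylidene γ-lactone (C7–CO–O–C9) and a C1 carbinol. The lactone carbonyl is removed from C7 (CO onto a ring alkyne C6≡C7), the carbinol comes from a C1 ketone, and C2=C3 from the saturated ketone.
2. Enabling feature: in the ten-membered ring the oxygen-bearing C1 and the alkene carbon C6 lie 1,6 to each other. A C1–C6 bond therefore gives a decalin (ring A: C1–C6; ring B: C1, C6–C10) whose ring-fusion epoxide and C7 ketone fragment to the C1 ketone and the C6≡C7 alkyne.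
3. The decalin is cut at C1–C2 (alkyllithium onto a vinylogous ester) and C5–C6 (reductive alkylation of a cyclohexane-1,3-dione). The dione is cut at C1–C6 (Claisen) and C9–C10 (aldol).
4. Forward order: ring B first, ring A second, epoxidation, then the shared C1–C6 bond is cleaved to release the ten-membered ring. The lactone ring is closed on the alkyne and reopened at the end.
5. Stereochemistry: C9 and C10 from an Evans syn aldol; C1 from a C9-hydroxyl-directed anti reduction; E at C6=C7 from tethered syn carbopalladation; ring-cis C2=C3 from ring strain; C3 and the epoxide face are erased.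

Key step: step 13

Assumption: ring atoms keep the target numbering C1–C10 in every intermediate, and C3 (racemic side-chain lactone 10) and the epoxide face of 19 are left unassigned because both are planarised in steps 13 and 15.

**Step 1**
Reactants: 1 (S)-4-benzyl-1,3-oxazolidin-2-one; 2 3-methylbutanoyl chloride
Product: 3 (S)-4-benzyl-3-(3-methylbutanoyl)-1,3-oxazolidin-2-one
Conditions: n-BuLi, THF, −78 °C; then 2, −78 → 0 °C
Reagents that add atoms: none
Why: N-acylation of the lithiated oxazolidinone by the acid chloride is the standard entry to an Evans imide and touches no stereocenter.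

**Step 2**
Reactants: 4 ethyl (2-methyl-1,3-dioxolan-2-yl)acetate
Product: 5 (2-methyl-1,3-dioxolan-2-yl)acetaldehyde
Conditions: DIBAL-H, CH2Cl2, −78 °C; Rochelle salt (used at once)
Reagents that add atoms: none
Why: Partial ester reduction stops at the aldehyde because the tetrahedral aluminium alkoxide is stable at −78 °C, and the ketone stays masked as its dioxolane.

**Step 3**
Reactants: 3 (S)-4-benzyl-3-(3-methylbutanoyl)-1,3-oxazolidin-2-one; 5 (2-methyl-1,3-dioxolan-2-yl)acetaldehyde
Product: 6 (4S)-4-benzyl-3-[(2S,3R)-3-hydroxy-4-(2-methyl-1,3-dioxolan-2-yl)-2-(propan-2-yl)butanoyl]-1,3-oxazolidin-2-one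
Conditions: Bu2BOTf, i-Pr2NEt, CH2Cl2, 0 °C; 5, −78 → 0 °C; pH 7 buffer, MeOH, H2O2
Reagents that add atoms: none
Why: Evans syn aldol, in which the Z-boron enolate reacts through a Zimmerman–Traxler chair on the face away from the benzyl group of the dipole-opposed auxiliary and so sets C10 (2S) and C9 (3R) together.

**Step 4**
Reactants: 6 aldol adduct
Product: 7 (4S)-4-benzyl-3-[(2S,3R)-3-(tert-butyldimethylsilyloxy)-4-(2-methyl-1,3-dioxolan-2-yl)-2-(propan-2-yl)butanoyl]-1,3-oxazolidin-2-one
Conditions: TBSOTf, 2,6-lutidine, CH2Cl2, −78 → 0 °C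
Reagents that add atoms: tert-butyldimethylsilyl trifluoromethanesulfonate, CC(C)(C)[Si](C)(C)OS(=O)(=O)C(F)(F)F
Why: Silylation of the hindered aldol carbinol with the buffered silyl triflate is standard, blocks retro-aldol and alkoxide chemistry in step 6, and should spare the ketone dioxolane at low temperature.

**Step 5**
Reactants: 7 silyl ether
Product: 8 (4S)-4-benzyl-3-[(2S,3R)-3-(tert-butyldimethylsilyloxy)-5-oxo-2-(propan-2-yl)hexanoyl]-1,3-oxazolidin-2-one
Conditions: PPTS, acetone/H2O, 50 °C
Reagents that add atoms: water, O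
Why: Mild acid-catalysed ketal hydrolysis frees the methyl ketone while the secondary TBS ether and the imide are expected to survive.

**Step 6**
Reactants: 8 keto imide
Product: 9 (4S,5R)-5-(tert-butyldimethylsilyloxy)-4-(propan-2-yl)cyclohexane-1,3-dione
Conditions: LiHMDS (2.2 equiv), THF, −78 → −20 °C; aq. NH4Cl, then 1 M HCl to pH 4 at 0 °C
Reagents that add atoms: none
Why: Intramolecular Claisen (Dieckmann-type) acylation, in which the kinetic methyl-side ketone enolate attacks the exocyclic imide carbonyl (6-exo-trig) and the oxazolidinone leaves; the α-branched imide C10–H is kinetically non-acidic (A1,3 strain) and the product rests as its dione enolate, so C9 and C10 are kept.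

**Step 7**
Reactants: 10 4-methyldihydrofuran-2(3H)-one (racemic)
Product: 12 ethyl 4-iodo-3-methylbutanoate, via trimethylsilyl 4-iodo-3-methylbutanoate 11 (not isolated)
Conditions: TMSI, MeCN, 60 °C; then EtOH, rt
Reagents that add atoms: iodotrimethylsilane, C[Si](C)(C)I; ethanol, CCO
Why: Silyl activation of the lactone carbonyl lets iodide open the ring by SN2 at the O–CH2 carbon, so the C2–C5 unit emerges with its ends differentiated as iodide (C2) and, after ethanolysis of the silyl ester, ester (C5).

**Step 8**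
Reactants: 12 ethyl 4-iodo-3-methylbutanoate
Product: 13 4-iodo-3-methylbutanal
Conditions: DIBAL-H, CH2Cl2, −78 °C; Rochelle salt (used at once)
Reagents that add atoms: none
Why: Low-temperature partial ester reduction as in step 2; the primary C–I bond is inert to DIBAL-H at −78 °C.

**Step 9**
Reactants: 9 dione; 13 4-iodo-3-methylbutanal
Product: 15 (4S,5R)-5-(tert-butyldimethylsilyloxy)-2-(4-iodo-3-methylbutyl)-4-(propan-2-yl)cyclohexane-1,3-dione, via alkylidene dione 14 (not isolated)
Conditions: L-proline (20 mol %), Hantzsch ester, CH2Cl2, rt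
Reagents that add atoms: none
Why: Organocatalytic reductive alkylation, in which a proline-mediated Knoevenagel condensation at the acidic C6 is followed by conjugate hydride transfer from the Hantzsch ester, should give clean C-monoalkylation under neutral conditions that spare the iodide and the β-silyloxy group.

**Step 10**
Reactants: 15 2-alkyl dione
Product: 16 (5R,6S)-5-(tert-butyldimethylsilyloxy)-2-(4-iodo-3-methylbutyl)-3-methoxy-6-(propan-2-yl)cyclohex-2-en-1-one
Conditions: Me2SO4, K2CO3, acetone, rt; chromatography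
Reagents that add atoms: dimethyl sulfate, COS(=O)(=O)OC
Why: O-Alkylation of the 2-alkyl dione anion by the hard sulfate should favour the oxygen on C7, remote from the isopropyl-bearing C10, which leaves the C1 carbonyl free; any regioisomer is removed by chromatography.

**Step 11**
Reactants: 16 iodoalkyl vinylogous ester
Product: 18 (3R,4R)-3-(tert-butyldimethylsilyloxy)-6-methyl-4-(propan-2-yl)-3,4,5,6,7,8-hexahydronaphthalen-1(2H)-one, via tertiary carbinol 17 (not isolated)
Conditions: t-BuLi (2.1 equiv), Et2O/pentane, −78 °C; then 1 M HCl, THF, 0 °C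
Reagents that add atoms: water, O
Why: Iodine–lithium exchange should outrun attack of t-BuLi on the hindered vinylogous-ester carbonyl, the primary alkyllithium then adds 1,2 to C1 through a six-membered transition state (intramolecular Stork–Danheiser), and acid ionises the tertiary allylic carbinol and hydrolyses the enol ether to the transposed C7 enone.

**Step 12**
Reactants: 18 bicyclic enone
Product: 19 (3R,4S)-3-(tert-butyldimethylsilyloxy)-4a,8a-epoxy-6-methyl-4-(propan-2-yl)octahydronaphthalen-1(2H)-one (C1,C6-epoxide, C7 ketone)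
Conditions: 30% H2O2, LiOH (cat.), MeOH, 0 °C
Reagents that add atoms: hydrogen peroxide, OO
Why: Weitz–Scheffer nucleophilic epoxidation, in which hydroperoxide adds to C1 and the enolate closes on oxygen; the face of attack is immaterial because C1 and C6 lose their configuration in step 13.

**Step 13**
Reactants: 19 epoxy ketone
Product: 22 (9R,10S)-9-(tert-butyldimethylsilyloxy)-3-methyl-10-(propan-2-yl)cyclodec-6-yn-1-one, via tosylhydrazone 20 (not isolated), via azoalkene carbinol 21 (not isolated)
Conditions: TsNHNH2, CH2Cl2/AcOH (1:1), −20 °C → rt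
Reagents that add atoms: none
Why: The C7 ketone condenses with the sulfonylhydrazide, the hydrazone opens the C6–O bond of the epoxide to the C7=C6 azoalkene carrying oxygen on C1, and collapse of that oxygen to the C1 carbonyl cleaves the C1–C6 bond, forms C6≡C7 and expels dinitrogen and sulfinate. The closest known reaction type is the Eschenmoser–Tanabe fragmentation of ring-fusion epoxides of Δ9,10-octal-1-ones to cyclodec-5-ynones. No ring is closed by bond formation: the ten-membered ring appears when the bond shared by the two six-membered rings is cut, so no cyclisation mode applies. No stereocenter is created; the epoxide carbons become sp2 and sp, C3 is untouched, and C9 and C10 pass through unchanged. The step needs chemoselectivity: the hydrazone can form only at C7, the bicycle holds the C1–C6 bond aligned with the azo π-system, and the cold, weakly acidic medium should prevent β-elimination of the C9 silyloxy group and epimerisation at C10 of the new ketone.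

**Step 14**
Reactants: 22 cyclodecynone
Product: 23 C1-O-trimethylsilyl enol ether of 22 (C1=C2)
Conditions: LDA, TMSCl, THF, −78 °C (in situ trapping); Et3N, pentane filtration (used crude)
Reagents that add atoms: chlorotrimethylsilane, C[Si](C)(C)Cl
Why: Kinetic deprotonation with in situ silyl trapping should take the C2 methylene proton rather than the hindered C10 methine, which fixes the enol silane regiochemistry and never forms the C10 enolate that could expel the C9 silyloxy group.

**Step 15**
Reactants: 23 enol silane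
Product: 24 (2Z,9R,10S)-9-(tert-butyldimethylsilyloxy)-3-methyl-10-(propan-2-yl)cyclodec-2-en-6-yn-1-one
Conditions: Pd(OAc)2 (1.1 equiv), MeCN, rt
Reagents that add atoms: none
Why: Saegusa–Ito oxidation, in which the palladium(II) enolate loses the C3 hydrogen by β-hydride elimination so that both C3 epimers converge on the C2=C3 enone; the ring-cis (Z) geometry is expected because a trans double bond is strongly disfavoured in a ten-membered ring that also holds an alkyne.

**Step 16**
Reactants: 24 silyloxy enynone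
Product: 25 (2Z,9R,10S)-9-hydroxy-3-methyl-10-(propan-2-yl)cyclodec-2-en-6-yn-1-one
Conditions: HF·pyridine, pyridine/THF, 0 °C → rt
Reagents that add atoms: none
Why: Pyridine-buffered fluoride desilylation is too mild for retro-aldol cleavage, β-elimination or acid-triggered transannular attack of the alkyne on the ketone.

**Step 17**
Reactants: 25 β-hydroxy enynone
Product: 26 (1R,2Z,9R,10S)-3-methyl-10-(propan-2-yl)cyclodec-2-en-6-yne-1,9-diol
Conditions: Me4NBH(OAc)3, MeCN/AcOH (1:1), −30 °C
Reagents that add atoms: none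
Why: Evans–Saksena reduction, in which the C9 hydroxyl exchanges onto boron and hydride is delivered internally to C1 through a chair-like six-membered transition state, should give the 1,3-anti diol (1R) with 1,2-reduction of the enone only.

**Step 18**
Reactants: 26 anti diol
Product: 27 (1R,2Z,6E,9R,10R)-1,9-dihydroxy-3-methyl-10-(propan-2-yl)cyclodeca-2,6-diene-7-carboxylic acid 9-lactone (E-alkylidene γ-butyrolactone, C1–OH free)
Conditions: PdCl2(PPh3)2 (5 mol %), SnCl2 (5 mol %), CO (7 atm), MeCN, 65 °C
Reagents that add atoms: carbon monoxide, [C-]#[O+]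
Why: Palladium-catalysed cyclocarbonylation of a homopropargylic alcohol, in which the alkoxycarbonyl–palladium unit on O9 adds syn across C6≡C7 in the 5-exo sense and the vinyl–palladium bond is protonated with retention, so the carbonyl on C7 and the hydrogen on C6 end up cis and only the E-alkylidene lactone with ring-cis C5/C8 can form; the C1 hydroxyl would need a seven-membered lactone.

**Step 19**
Reactants: 27 hydroxy lactone
Product: 29 prop-2-en-1-yl (1R,2Z,6E,9R,10S)-1,9-dihydroxy-3-methyl-10-(propan-2-yl)cyclodeca-2,6-diene-7-carboxylate, via lithium carboxylate 28 (not isolated)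
Conditions: LiOH (1.1 equiv), THF/H2O, 0 °C; evaporate; allyl bromide, DMF, 0 °C → rt (used at once)
Reagents that add atoms: lithium hydroxide, [Li+].[OH-]; allyl bromide, C=CCBr
Why: Saponification opens the lactone and SN2 O-alkylation of the carboxylate traps the open form as an ester before it can relactonise, while the hydroxyls are not alkylated in the absence of strong base.

**Step 20**
Reactants: 29 dihydroxy allyl ester
Product: 30 prop-2-en-1-yl (1R,2Z,6E,9R,10S)-1,9-diacetoxy-3-methyl-10-(propan-2-yl)cyclodeca-2,6-diene-7-carboxylate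
Conditions: Ac2O, pyridine, DMAP (cat.), CH2Cl2, 0 °C → rt
Reagents that add atoms: acetic anhydride, CC(=O)OC(C)=O
Why: DMAP-catalysed acetylation esterifies both secondary carbinols, and capping the C9 hydroxyl removes the lactonisation pathway.

**Step 21**
Reactants: 30 diacetate allyl ester
Product: 31 (1R,2Z,6E,9R,10S)-1,9-diacetoxy-3-methyl-10-(propan-2-yl)cyclodeca-2,6-diene-7-carboxylic acid (CNP0172943.1)
Conditions: Pd(PPh3)4 (5 mol %), morpholine, THF, 0 °C
Reagents that add atoms: none
Why: Tsuji–Trost deallylation, in which palladium(0) should ionise the unhindered primary allyl ester far faster than the hindered secondary ring allylic acetate at C1 and morpholine traps the π-allyl fragment, leaving the free acid.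

**Compound list**
1 | (S)-4-benzyl-1,3-oxazolidin-2-one | O=C1N[C@@H](Cc2ccccc2)CO1 | starting material
2 | 3-methylbutanoyl chloride | CC(C)CC(=O)Cl | starting material
3 | (S)-4-benzyl-3-(3-methylbutanoyl)-1,3-oxazolidin-2-one | CC(C)CC(=O)N1[C@@H](Cc2ccccc2)COC1=O | intermediate
4 | ethyl (2-methyl-1,3-dioxolan-2-yl)acetate | CCOC(=O)CC1(C)OCCO1 | starting material
5 | (2-methyl-1,3-dioxolan-2-yl)acetaldehyde | O=CCC1(C)OCCO1 | intermediate
6 | (4S)-4-benzyl-3-[(2S,3R)-3-hydroxy-4-(2-methyl-1,3-dioxolan-2-yl)-2-(propan-2-yl)butanoyl]-1,3-oxazolidin-2-one | CC1(OCCO1)C[C@@H](O)[C@H](C(C)C)C(=O)N2[C@@H](Cc3ccccc3)COC2=O | intermediate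
7 | (4S)-4-benzyl-3-[(2S,3R)-3-(tert-butyldimethylsilyloxy)-4-(2-methyl-1,3-dioxolan-2-yl)-2-(propan-2-yl)butanoyl]-1,3-oxazolidin-2-one | CC1(OCCO1)C[C@@H](O[Si](C)(C)C(C)(C)C)[C@H](C(C)C)C(=O)N2[C@@H](Cc3ccccc3)COC2=O | intermediate
8 | (4S)-4-benzyl-3-[(2S,3R)-3-(tert-butyldimethylsilyloxy)-5-oxo-2-(propan-2-yl)hexanoyl]-1,3-oxazolidin-2-one | CC(=O)C[C@@H](O[Si](C)(C)C(C)(C)C)[C@H](C(C)C)C(=O)N1[C@@H](Cc2ccccc2)COC1=O | intermediate
9 | (4S,5R)-5-(tert-butyldimethylsilyloxy)-4-(propan-2-yl)cyclohexane-1,3-dione (C1, C7 carbonyls; C6 between them) | O=C1CC(=O)C[C@@H](O[Si](C)(C)C(C)(C)C)[C@@H]1C(C)C | intermediate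
10 | 4-methyldihydrofuran-2(3H)-one, racemic | CC1COC(=O)C1 | starting material
11 | trimethylsilyl 4-iodo-3-methylbutanoate (not isolated) | C[Si](C)(C)OC(=O)CC(C)CI | intermediate
12 | ethyl 4-iodo-3-methylbutanoate | CCOC(=O)CC(C)CI | intermediate
13 | 4-iodo-3-methylbutanal | O=CCC(C)CI | intermediate
14 | (4S,5R)-5-(tert-butyldimethylsilyloxy)-2-(4-iodo-3-methylbutylidene)-4-(propan-2-yl)cyclohexane-1,3-dione (not isolated) | O=C1C(=CCC(C)CI)C(=O)C[C@@H](O[Si](C)(C)C(C)(C)C)[C@@H]1C(C)C | intermediate
15 | (4S,5R)-5-(tert-butyldimethylsilyloxy)-2-(4-iodo-3-methylbutyl)-4-(propan-2-yl)cyclohexane-1,3-dione (C3 epimers) | O=C1C(CCC(C)CI)C(=O)C[C@@H](O[Si](C)(C)C(C)(C)C)[C@@H]1C(C)C | intermediate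
16 | (5R,6S)-5-(tert-butyldimethylsilyloxy)-2-(4-iodo-3-methylbutyl)-3-methoxy-6-(propan-2-yl)cyclohex-2-en-1-one (C1 ketone, C7 enol ether) | O=C1C(CCC(C)CI)=C(OC)C[C@@H](O[Si](C)(C)C(C)(C)C)[C@@H]1C(C)C | intermediate
17 | (3R,4S)-3-(tert-butyldimethylsilyloxy)-1-methoxy-6-methyl-4-(propan-2-yl)-3,4,5,6,7,8-hexahydronaphthalen-4a(2H)-ol (C1 carbinol, not isolated) | COC1=C2CCC(C)CC2(O)[C@@H](C(C)C)[C@H](O[Si](C)(C)C(C)(C)C)C1 | intermediate
18 | (3R,4R)-3-(tert-butyldimethylsilyloxy)-6-methyl-4-(propan-2-yl)-3,4,5,6,7,8-hexahydronaphthalen-1(2H)-one (C7 ketone, C1=C6) | O=C1C[C@@H](O[Si](C)(C)C(C)(C)C)[C@H](C(C)C)C2=C1CCC(C)C2 | intermediate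
19 | (3R,4S)-3-(tert-butyldimethylsilyloxy)-4a,8a-epoxy-6-methyl-4-(propan-2-yl)octahydronaphthalen-1(2H)-one (either epoxide face, C3 epimers) | O=C1C[C@@H](O[Si](C)(C)C(C)(C)C)[C@H](C(C)C)C2(O3)CC(C)CCC123 | intermediate
20 | N-tosylhydrazone of 19 at C7 (not isolated) | Cc1ccc(cc1)S(=O)(=O)NN=C1C[C@@H](O[Si](C)(C)C(C)(C)C)[C@H](C(C)C)C2(O3)CC(C)CCC123 | intermediate
21 | C7-(tosyldiazenyl) C6=C7 alkene with C1 carbinol (azoalkene, not isolated) | Cc1ccc(cc1)S(=O)(=O)N=NC1=C2CCC(C)CC2(O)[C@@H](C(C)C)[C@H](O[Si](C)(C)C(C)(C)C)C1 | intermediate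
22 | (9R,10S)-9-(tert-butyldimethylsilyloxy)-3-methyl-10-(propan-2-yl)cyclodec-6-yn-1-one (C3 epimers) | O=C1CC(C)CCC#CC[C@@H](O[Si](C)(C)C(C)(C)C)[C@@H]1C(C)C | intermediate
23 | (9R,10S)-9-(tert-butyldimethylsilyloxy)-3-methyl-10-(propan-2-yl)-1-(trimethylsilyloxy)cyclodec-1-en-6-yne | C[Si](C)(C)OC1=CC(C)CCC#CC[C@@H](O[Si](C)(C)C(C)(C)C)[C@@H]1C(C)C | intermediate
24 | (2Z,9R,10S)-9-(tert-butyldimethylsilyloxy)-3-methyl-10-(propan-2-yl)cyclodec-2-en-6-yn-1-one | O=C1/C=C(/C)CCC#CC[C@@H](O[Si](C)(C)C(C)(C)C)[C@@H]1C(C)C | intermediate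
25 | (2Z,9R,10S)-9-hydroxy-3-methyl-10-(propan-2-yl)cyclodec-2-en-6-yn-1-one | O=C1/C=C(/C)CCC#CC[C@@H](O)[C@@H]1C(C)C | intermediate
26 | (1R,2Z,9R,10S)-3-methyl-10-(propan-2-yl)cyclodec-2-en-6-yne-1,9-diol | O[C@@H]1/C=C(/C)CCC#CC[C@@H](O)[C@@H]1C(C)C | intermediate
27 | (1R,2Z,6E,9R,10R)-1,9-dihydroxy-3-methyl-10-(propan-2-yl)cyclodeca-2,6-diene-7-carboxylic acid 9-lactone | O[C@@H]1/C=C(/C)CC/C=C2/C(=O)O[C@H](C2)[C@@H]1C(C)C | intermediate
28 | lithium (1R,2Z,6E,9R,10S)-1,9-dihydroxy-3-methyl-10-(propan-2-yl)cyclodeca-2,6-diene-7-carboxylate (not isolated) | O[C@@H]1/C=C(/C)CC/C=C(/C(=O)[O-])C[C@@H](O)[C@@H]1C(C)C.[Li+] | intermediate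
29 | prop-2-en-1-yl (1R,2Z,6E,9R,10S)-1,9-dihydroxy-3-methyl-10-(propan-2-yl)cyclodeca-2,6-diene-7-carboxylate | O[C@@H]1/C=C(/C)CC/C=C(/C(=O)OCC=C)C[C@@H](O)[C@@H]1C(C)C | intermediate
30 | prop-2-en-1-yl (1R,2Z,6E,9R,10S)-1,9-diacetoxy-3-methyl-10-(propan-2-yl)cyclodeca-2,6-diene-7-carboxylate | CC(=O)O[C@@H]1/C=C(/C)CC/C=C(/C(=O)OCC=C)C[C@@H](OC(C)=O)[C@@H]1C(C)C | intermediate
31 | (1R,2Z,6E,9R,10S)-1,9-diacetoxy-3-methyl-10-(propan-2-yl)cyclodeca-2,6-diene-7-carboxylic acid | CC(=O)O[C@@H]1/C=C(/C)CC/C=C(/C(=O)O)C[C@@H](OC(C)=O)[C@@H]1C(C)C | target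

**Step count**
Total: 21 steps. Longest linear sequence: 18 steps (1 → 3 → 6 → 7 → 8 → 9 → 15 → 16 → 18 → 19 → 22 → 23 → 24 → 25 → 26 → 27 → 29 → 30 → 31).

**Steps most likely to fail**

Step 11. The exchange–cyclisation may lose the race to direct attack of t-BuLi on the C1 carbonyl or to deprotonation at C10 or C8; either deprotonation starts β-elimination of the silyloxy group and aromatisation of ring B. The fallback sets out from dione 9 and rejoins the route at enone 18, closing ring A by olefin metathesis instead of by a carbanion. Palladium(0)-catalysed C-allylation of 9 with allyl methyl carbonate should give the 2-allyl dione F1. O-Methylation as in step 10 gives the vinylogous ester F2. 1,2-Addition of 2-methylallylmagnesium chloride at C1 and acidic work-up (intermolecular Stork–Danheiser) gives the 2-allyl-3-(2-methylallyl) enone F3. Ring-closing metathesis with a second-generation Grubbs catalyst joins C3 and C4 to give the bicyclic dienone F4. Homogeneous hydrogenation (Crabtree's catalyst, H2) of the trisubstituted C3=C4 bond, which the tetrasubstituted conjugated C1=C6 bond should resist, returns 18.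

Step 15. Palladium(II) may be diverted by the strained ring alkyne, and the syn β-hydride elimination could deliver the ring-trans enone. The fallback sets out from ketone 22 and rejoins at enone 24 without palladium and without the enol silane. The kinetic lithium enolate (LDA, −78 °C) is selenenylated with PhSeBr to the 2-(phenylselanyl) ketone F5. Oxidation with H2O2/pyridine at 0 °C triggers selenoxide syn-elimination toward C3. Any ring-trans isomer would then be relaxed to 24 with catalytic iodine in daylight.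

Step 18. The free hydroxyls may add to the palladium-activated alkyne (transannular from O1 or 5-endo from O9) instead of being carbonylated, or the allylic C1 carbinol may ionise in the Lewis-acidic medium. The fallback sets out from diol 26 and rejoins at lactone 27, separating hydrometalation from carbonylation. Silylation of both hydroxyls with 1,1,3,3-tetramethyldisilazane gives the bis(dimethylsilyl) ether F6. Platinum-catalysed intramolecular syn-hydrosilylation from O9 (5-exo-dig, Karstedt's catalyst) gives the oxasilolane F7 with silicon on C7 and hydrogen on C6. Iododesilylation with retention (N-iodosuccinimide, then fluoride work-up that also frees both hydroxyls) gives the 7-iodo diene diol F8. Palladium(0)-catalysed carbonylative lactonisation of the vinyl iodide onto the C9 hydroxyl (Pd(PPh3)4, CO, Et3N) closes lactone 27.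

**Further compounds**
F1 | step 11 | (4S,5R)-2-allyl-5-(tert-butyldimethylsilyloxy)-4-(propan-2-yl)cyclohexane-1,3-dione | O=C1C(CC=C)C(=O)C[C@@H](O[Si](C)(C)C(C)(C)C)[C@@H]1C(C)C
F2 | step 11 | (5R,6S)-2-allyl-5-(tert-butyldimethylsilyloxy)-3-methoxy-6-(propan-2-yl)cyclohex-2-en-1-one | O=C1C(CC=C)=C(OC)C[C@@H](O[Si](C)(C)C(C)(C)C)[C@@H]1C(C)C
F3 | step 11 | (4R,5R)-2-allyl-5-(tert-butyldimethylsilyloxy)-3-(2-methylallyl)-4-(propan-2-yl)cyclohex-2-en-1-one | O=C1C[C@@H](O[Si](C)(C)C(C)(C)C)[C@H](C(C)C)C(CC(C)=C)=C1CC=C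
F4 | step 11 | (3R,4R)-3-(tert-butyldimethylsilyloxy)-6-methyl-4-(propan-2-yl)-3,4,5,8-tetrahydronaphthalen-1(2H)-one | O=C1C[C@@H](O[Si](C)(C)C(C)(C)C)[C@H](C(C)C)C2=C1CC=C(C)C2
F5 | step 15 | (9R,10S)-9-(tert-butyldimethylsilyloxy)-3-methyl-2-(phenylselanyl)-10-(propan-2-yl)cyclodec-6-yn-1-one | O=C1C([Se]c2ccccc2)C(C)CCC#CC[C@@H](O[Si](C)(C)C(C)(C)C)[C@@H]1C(C)C
F6 | step 18 | (1R,2Z,9R,10S)-1,9-bis(dimethylsilyloxy)-3-methyl-10-(propan-2-yl)cyclodec-2-en-6-yne | C[SiH](C)O[C@@H]1/C=C(/C)CCC#CC[C@@H](O[SiH](C)C)[C@@H]1C(C)C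
F7 | step 18 | 2,2-dimethyl-1,2-oxasilolane spanning O9 and C7 with exocyclic C7=C6 (H on C6 cis to Si), C1-O-dimethylsilyl ether | C[SiH](C)O[C@@H]1/C=C(/C)CC/C=C2/[Si](C)(C)O[C@H](C2)[C@@H]1C(C)C
F8 | step 18 | (1R,2Z,6E,9R,10S)-7-iodo-3-methyl-10-(propan-2-yl)cyclodeca-2,6-diene-1,9-diol | O[C@@H]1/C=C(/C)CC/C=C(/I)C[C@@H](O)[C@@H]1C(C)C
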